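- Two questions, and you want a quick number for both:

1. amount of target at the end, in percent of the starting material charged for epsilon, delta, alpha, zeta, in this order
2. how that number moves from the first to the last of them (falls all the way / hardly changes / falls, then rises / rises all the way / rises, then falls)

all flasks: starting material 0.20 M; initiator 2 mol%
- Sunday's: partner 1.3 equiv; transfer agent 0.20 M; run made earlier
- Friday's: partner 11 equiv; transfer agent 0.20 M; run made earlier
- epsilon: partner 1.00 equiv; transfer agent 0.200 M; time 8.0 h
- delta: partner 2.00 equiv; transfer agent 0.200 M; time 8.0 h
- alpha: partner 4.00 equiv; transfer agent 0.200 M; time 8.0 h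
- zeta: partner 8.00 equiv; transfer agent 0.200 M; time 8.0 h

- what was read earlier has a scatter of 1 percentage point, one standard deviation
- steps under discussion: initiator -> 2 initiating radical; starting material + initiating radical -> capped initiator + first chain carrier; partner + first chain carrier -> target + second chain carrier; starting material + second chain carrier -> by-product + first chain carrier; transfer agent + first chain carrier -> side product + idle radical; 2 idle radical -> ended radicals; 2 second chain carrier -> ended chains; partner + target -> over-reaction product
- "hardly changes" means that all values lie within two and a half points (for a concentration: within two and a half percent of the largest)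

- Sunday's (time / h: target / %, starting material / %): 0.333: 6.5, 92.1; 0.667: 12.4, 85.7; 1.50: 18.2, 76.1; 4.00: 23.0, 67.7
- Friday's (time / h: target / %, starting material / %): 0.500: 28.6, 63.5; 1.33: 32.9, 32.7; 2.50: 23.5, 16.4; 4.00: 11.0, 11.0

(each reading ± 1 percentage point)

- Your hunch is that more partner buys more target. I'd reckon on two things instead: how much target gets made, and how much of it outlasts the wait in [partner].
- I use the **loss constant**: over-reaction product formed per hour, per unit of target, per mole per litre of partner.
- Take Friday's last two readings. I count starting material gone but not found as target as over-reaction product, and that count grows by 17.9% of the charge in 1.50 h.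
- Friday's target falls over those hours, so I replace its curve by the mean of the two readings, 17.2%. With Friday's [partner] near 1.85 M, that gives 0.373 M⁻¹ h⁻¹.
- Now check the mean. An exponential fall has a mean of 16.5%, so mine runs 4.76% high, which is smaller than the 11.2% scatter on the count.
- For supply, I scale Sunday's consumed starting material with the partner charge, capped at the whole charge, and treat it as made by 1.50 h. From then on, target decays pseudo-first-order at the loss constant times charged [partner].
- My row is 15.3%, 18.8%, 14.3%, 2.07%, so it rises, then falls.
- The forecast gave 18%, 24%, 17% and 4%, with the shape "rises, then falls": “With little partner the chain stalls; with much, target is overcooked.”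
- The flasks give 14.7%, 18.8%, 14.1% and 3.08%, and the shape is rises, then falls.

    initiator → 2 initiating radical (k = 0.0122 min⁻¹)
    starting material + initiating radical → capped initiator + first chain carrier (k = 13600 M⁻¹ s⁻¹)
    partner + first chain carrier → target + second chain carrier (k = 1.88 × 10⁵ M⁻¹ min⁻¹)
    starting material + second chain carrier → by-product + first chain carrier (k = 58900 M⁻¹ min⁻¹)
    transfer agent + first chain carrier → side product + idle radical (kL = 28900 M⁻¹ min⁻¹)
    2 idle radical → ended radicals (k = 1.40 × 10⁸ M⁻¹ s⁻¹)
    2 second chain carrier → ended chains (k = 6.00 × 10⁶ M⁻¹ s⁻¹)
    partner + target → over-reaction product (k = 0.00726 M⁻¹ min⁻¹)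

- Zeta proves the reason: with the partner + target step struck out, target stands at 90.9%, against 3.08% with it. That is a surviving share of 3.39%, and the loss constant, with zeta's end [partner] applied from 1.50 h on, puts it at 4.90%. In epsilon, the loss constant at charged [partner] gives target a half-life of 9.29 h, the flask's own being 8.0 h, and at 8.0 h epsilon makes target at 0.0445 of the rate at which it loses it.

The numbers in the tables were computed from invented constants, and the scatter is random.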